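Ring B is treated as a masked 2-pyrone: its 1,2,4-pattern (C1' on flavanone C2, C3' on ring E, C4'-OH) maps onto C6, an alkyne carbon and C3 of a 3-oxy-2-pyrone. A diisopropylsilylene joins the pyrone 3-OH to the ring E C4''' phenol, so the C3''' ethynyl group can only add across pyrone C3/C6. One thermal operation forms C3'–C4' and C1'–C2', expels CO2 and delivers the biaryl. The precursor is a (2S)-5,7-di-O-benzyl flavanone bearing the pyrone at C2, silicon-linked to a (2R,3R)-3''-O-TBS-5'',7''-di-O-benzyl-3'''-ethynyl dihydroflavonol. Both halves are made enantioselectively beforehand, so the cycloaddition creates no lasting stereocentre.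

Key step: step 17

Remark on the chemistry: 3-hydroxy-2-oxo-2H-pyran-6-carboxylic acid is assumed to be purchasable (otherwise it comes from galactaric acid by the classical dehydrative cyclisation); the C3'' hydroxyl is carried as a tert-butyldimethylsilyl ether, because a benzyl ether there would need alkylation under base, which opens or epimerises ring C of a dihydroflavonol, whereas the silyl ether goes on with a silyl triflate and leaves in the same fluoride step as the tether.

Step 1
Reactants: 1 2,4,6-trihydroxyacetophenone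
Product: 2 1-[2,4-bis(benzyloxy)-6-hydroxyphenyl]ethan-1-one
Conditions: BnBr (2.1 equiv), K2CO3, DMF, rt
Reagents that add atoms: benzyl bromide, BrCc1ccccc1
Why: Williamson etherification, in which the hydroxyl hydrogen-bonded to the acetyl carbonyl is the least nucleophilic and should stay free when two equivalents of halide are used.

Step 2
Reactants: 3 3-hydroxy-2-oxo-2H-pyran-6-carboxylic acid
Product: 4 3-hydroxy-6-(hydroxymethyl)-2H-pyran-2-one
Conditions: BH3·THF (3 equiv), THF, 0 °C to rt; MeOH quench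
Reagents that add atoms: none
Why: Chemoselective borane reduction of a carboxylic acid through its acyloxyborane, which should be much faster than attack on the conjugated lactone carbonyl or the electron-poor ring alkenes.

Step 3
Reactants: 4 3-hydroxy-6-(hydroxymethyl)-2H-pyran-2-one
Product: 5 6-(hydroxymethyl)-3-[(4-methoxybenzyl)oxy]-2H-pyran-2-one
Conditions: PMBCl (1.05 equiv), K2CO3 (1.1 equiv), Bu4NI (cat.), DMF, rt
Reagents that add atoms: 4-methoxybenzyl chloride, COc1ccc(CCl)cc1
Why: Williamson O-alkylation in which carbonate deprotonates only the acidic enolic 3-OH, so the primary alcohol should remain free.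

Step 4
Reactants: 5 6-(hydroxymethyl)-3-[(4-methoxybenzyl)oxy]-2H-pyran-2-one
Product: 6 3-[(4-methoxybenzyl)oxy]-2-oxo-2H-pyran-6-carbaldehyde
Conditions: Dess–Martin periodinane, CH2Cl2, rt
Reagents that add atoms: none
Why: Dess–Martin oxidation of a primary alcohol to the aldehyde under neutral conditions that leave the pyrone and the PMB ether intact.

Step 5
Reactants: 2 1-[2,4-bis(benzyloxy)-6-hydroxyphenyl]ethan-1-one; 6 3-[(4-methoxybenzyl)oxy]-2-oxo-2H-pyran-6-carbaldehyde
Product: 8 6-{(1R)-3-[2,4-bis(benzyloxy)-6-hydroxyphenyl]-1-hydroxy-3-oxopropyl}-3-[(4-methoxybenzyl)oxy]-2H-pyran-2-one, via bis-silyl enol ether 7 (not isolated)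
Conditions: 2, TMSOTf (2.3 equiv), Et3N, CH2Cl2, 0 °C; evaporate, pentane, filter; then 6, SiCl4, (R,R)-bisphosphoramide [two 2,2'-bis(methylamino)-1,1'-binaphthyl phosphoramide units joined by an N,N'-dimethylpentane-1,5-diamine linker] (5 mol%), iPr2NEt (10 mol%), CH2Cl2, −78 °C; aq. NaHCO3
Reagents that add atoms: trimethylsilyl trifluoromethanesulfonate, C[Si](C)(C)OS(=O)(=O)C(F)(F)F (its silyl groups are in 7 only; 8 holds nothing but the two reactants)
Why: Lewis-base-catalysed Mukaiyama aldol addition, in which the chiral phosphoramide-bound trichlorosilyl cation activates the aldehyde and should expose its Re face to the methyl-ketone silyl enol ether, setting the (R)-carbinol, while aqueous work-up frees the carbinol and the labile aryl silyl ether.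

Step 6
Reactants: 8 the (R)-aldol
Product: 9 (2S)-5,7-bis(benzyloxy)-2-{3-[(4-methoxybenzyl)oxy]-2-oxo-2H-pyran-6-yl}chroman-4-one
Conditions: PPh3, DIAD, THF, 0 °C to rt
Reagents that add atoms: none
Why: Intramolecular Mitsunobu etherification, in which the phenol displaces the activated carbinol oxygen with inversion, so the (R)-carbinol should give the (2S)-flavanone; the electron-poor pyrone disfavours ionisation and thereby loss of configuration.

Step 7
Reactants: 9 the PMB-protected pyronyl flavanone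
Product: 10 (2S)-5,7-bis(benzyloxy)-2-(3-hydroxy-2-oxo-2H-pyran-6-yl)chroman-4-one
Conditions: TFA, anisole (excess), CH2Cl2, 0 °C
Reagents that add atoms: none
Why: Acidolysis of the 4-methoxybenzyl ether with Friedel–Crafts capture of the benzylic cation by anisole, under which benzyl ethers survive and C2, which faces neither base nor a cation-stabilising group, should keep its configuration.

Step 8
Reactants: 2 1-[2,4-bis(benzyloxy)-6-hydroxyphenyl]ethan-1-one
Product: 11 1-[2,4-bis(benzyloxy)-6-(methoxymethoxy)phenyl]ethan-1-one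
Conditions: NaH, MOMCl, DMF, 0 °C to rt
Reagents that add atoms: chloromethyl methyl ether, COCCl
Why: Williamson-type O-alkylation of the sodium phenoxide, whose formation overcomes the hydrogen bond to the carbonyl.

Step 9
Reactants: 12 4-hydroxy-3-iodobenzaldehyde
Product: 13 3-iodo-4-(methoxymethoxy)benzaldehyde
Conditions: MOMCl, iPr2NEt, CH2Cl2, 0 °C to rt
Reagents that add atoms: chloromethyl methyl ether, COCCl
Why: Williamson-type O-alkylation of an acidic phenol with an amine base, which masks the phenol so that it neither deactivates the aldehyde in the condensation nor interferes later.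

Step 10
Reactants: 11 the MOM-protected acetophenone; 13 3-iodo-4-(methoxymethoxy)benzaldehyde
Product: 14 (E)-1-[2,4-bis(benzyloxy)-6-(methoxymethoxy)phenyl]-3-[3-iodo-4-(methoxymethoxy)phenyl]prop-2-en-1-one
Conditions: KOH, EtOH/THF, rt
Reagents that add atoms: none
Why: Claisen–Schmidt condensation, in which aldol addition and E1cB dehydration should give the conjugated (E)-enone and the masked 2'-oxygen cannot cyclise onto it.

Step 11
Reactants: 14 the (E)-chalcone
Product: 15 [2,4-bis(benzyloxy)-6-(methoxymethoxy)phenyl]{(2R,3S)-3-[3-iodo-4-(methoxymethoxy)phenyl]oxiran-2-yl}methanone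
Conditions: poly-L-leucine, urea–H2O2, DBU, THF, rt
Reagents that add atoms: urea–hydrogen peroxide, OO.NC(N)=O
Why: Juliá–Colonna epoxidation (Weitz–Scheffer addition of hydroperoxide inside the helical poly-L-leucine), which for (E)-chalcones delivers oxygen to the face that gives the (2R,3S)-trans-epoxide.

Step 12
Reactants: 15 the (2R,3S)-epoxy ketone
Product: 16 (2R,3R)-5,7-bis(benzyloxy)-3-hydroxy-2-(4-hydroxy-3-iodophenyl)chroman-4-one
Conditions: conc. HCl, MeOH/THF, 55 °C
Reagents that add atoms: none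
Why: Acid removes both MOM acetals and the freed 2'-phenol opens the epoxide at the benzylic carbon in a 6-endo oxa-cyclisation, so C3'' keeps the configuration of the epoxide carbon next to the carbonyl and C2'' should settle trans (diequatorial) to it.

Step 13
Reactants: 16 the iodo dihydroflavonol diol
Product: 17 (2R,3R)-5,7-bis(benzyloxy)-3-(tert-butyldimethylsilyloxy)-2-[4-(tert-butyldimethylsilyloxy)-3-iodophenyl]chroman-4-one
Conditions: TBSOTf (2.6 equiv), 2,6-lutidine, CH2Cl2, −78 to 0 °C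
Reagents that add atoms: tert-butyldimethylsilyl trifluoromethanesulfonate, CC(C)(C)[Si](C)(C)OS(=O)(=O)C(F)(F)F
Why: O-silylation with a silyl triflate and a hindered pyridine base protects the phenol and the hindered C3'' alcohol without forming the alkoxide that would open ring C.

Step 14
Reactants: 17 the bis-TBS aryl iodide; 18 ethynyltrimethylsilane
Product: 19 (2R,3R)-5,7-bis(benzyloxy)-3-(tert-butyldimethylsilyloxy)-2-{4-(tert-butyldimethylsilyloxy)-3-[(trimethylsilyl)ethynyl]phenyl}chroman-4-one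
Conditions: PdCl2(PPh3)2 (cat.), CuI (cat.), Et3N, THF, rt to 40 °C
Reagents that add atoms: ethynyltrimethylsilane (18), C#C[Si](C)(C)C
Why: Sonogashira coupling of an aryl iodide under mild amine conditions, in which the silylated phenol cannot cyclise onto the new alkyne.

Step 15
Reactants: 19 the silylated alkyne
Product: 20 (2R,3R)-5,7-bis(benzyloxy)-3-(tert-butyldimethylsilyloxy)-2-(3-ethynyl-4-hydroxyphenyl)chroman-4-one
Conditions: TBAF/AcOH (1:1, 2.2 equiv), THF, 0 °C
Reagents that add atoms: none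
Why: Buffered fluoride desilylation, which should cleave the aryl silyl ether and the alkynyl C–Si bond far faster than the hindered secondary silyl ether, the acetic acid keeping the ortho-ethynylphenol from cyclising to a benzofuran and C2'' from epimerising through the phenoxide.

Step 16
Reactants: 20 the ethynylphenol dihydroflavonol; 21 dichlorodiisopropylsilane; 10 the hydroxypyrone flavanone
Product: 23 (2S)-5,7-bis(benzyloxy)-2-[3-({[4-((2R,3R)-5,7-bis(benzyloxy)-3-(tert-butyldimethylsilyloxy)-4-oxochroman-2-yl)-2-ethynylphenoxy]diisopropylsilyl}oxy)-2-oxo-2H-pyran-6-yl]chroman-4-one, via chlorosilane 22 (not isolated)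
Conditions: 20, 21 (1.5 equiv), Et3N, CH2Cl2, −40 to 0 °C; volatiles off in vacuo; then 10, imidazole, CH2Cl2/DMF, 0 °C to rt; filtration through Et3N-washed silica
Reagents that add atoms: dichlorodiisopropylsilane (21), CC(C)[Si](Cl)(Cl)C(C)C
Why: Stepwise nucleophilic substitution at silicon (unsymmetrical silyl ketal formation), in which the isopropyl groups make the second chloride much slower to leave than the first, so the monochloride can be formed from the phenol and then taken by the acidic pyrone hydroxyl.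

Step 17
Reactants: 23 the silicon-tethered pyrone–alkyne
Product: 25 2-[(2S)-5,7-bis(benzyloxy)-4-oxochroman-2-yl]-10-[(2R,3R)-5,7-bis(benzyloxy)-3-(tert-butyldimethylsilyloxy)-4-oxochroman-2-yl]-6,6-diisopropyldibenzo[d,f][1,3,2]dioxasilepine, via bridged lactone 24 (not isolated)
Conditions: PhMe (0.005 M), BHT (cat.), sealed tube, 140–160 °C
Reagents that add atoms: none
Why: Proposed new method: on heating, the C3''' ethynyl group, held over the diene by the O–Si–O bridge, should add in a concerted intramolecular [4+2] cycloaddition across pyrone C3 and C6 (new bonds C3'–C4' and C1'–C2') to give the bridged lactone 24, which loses CO2 by retro-[4+2] fragmentation and so becomes the benzene ring B. The closest known reaction types are the thermal Diels–Alder/decarboxylation of 2-pyrones with alkynes and silicon-tethered intramolecular Diels–Alder reactions; untested is a silylene that joins a 3-pyronyl oxygen to an ortho-ethynylphenol oxygen. Ring B closes by cycloaddition followed by extrusion, and the seven-membered dibenzo[d,f][1,3,2]dioxasilepine closes in the same event as the fused tether ring of an intramolecular Diels–Alder reaction whose tether sits on a diene terminus (C3'–C4' is its ring-closing bond). No stereocentre survives: the two bridgehead centres of 24 are erased on CO2 loss, so both facial adducts converge on 25, and the biaryl axis inside the seven-membered ring is expected to flip freely. The step needs regioselectivity (aryl-bearing alkyne carbon to pyrone C3) and ring closure in preference to intermolecular addition; the five-atom tether allows only that orientation and high dilution secures the second, while the neutral, reagent-free medium leaves C2, C2'' and C3'' alone.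

Step 18
Reactants: 25 the silylene-bridged biaryl
Product: 26 (2R,3R)-5,7-bis(benzyloxy)-2-{3-[5-((2S)-5,7-bis(benzyloxy)-4-oxochroman-2-yl)-2-hydroxyphenyl]-4-hydroxyphenyl}-3-hydroxychroman-4-one
Conditions: HF·pyridine, pyridine, THF, 0 °C to rt
Reagents that add atoms: none
Why: Fluoride-driven Si–O cleavage in an acidic buffer should open the bis(aryloxy)silane ring and remove the secondary silyl ether while the benzyl ethers and the three stereocentres stay untouched.

Step 19
Reactants: 26 the tetra-O-benzyl biflavonoid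
Product: 27 (2R,3R)-2-{3-[5-((2S)-5,7-dihydroxy-4-oxochroman-2-yl)-2-hydroxyphenyl]-4-hydroxyphenyl}-3,5,7-trihydroxychroman-4-one (CNP0201582.1)
Conditions: H2 (1 atm), 10% Pd/C, EtOAc/MeOH, rt
Reagents that add atoms: none
Why: Catalytic hydrogenolysis of the four aryl benzyl ethers under neutral conditions, which should not epimerise C2 or C2'' of the free 4'-hydroxy systems.

Compound list
1 | 2,4,6-trihydroxyacetophenone | CC(=O)c1c(O)cc(O)cc1O | starting material
2 | 1-[2,4-bis(benzyloxy)-6-hydroxyphenyl]ethan-1-one | CC(=O)c1c(O)cc(OCc2ccccc2)cc1OCc1ccccc1 | intermediate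
3 | 3-hydroxy-2-oxo-2H-pyran-6-carboxylic acid | OC(=O)c1ccc(O)c(=O)o1 | starting material
4 | 3-hydroxy-6-(hydroxymethyl)-2H-pyran-2-one | OCc1ccc(O)c(=O)o1 | intermediate
5 | 6-(hydroxymethyl)-3-[(4-methoxybenzyl)oxy]-2H-pyran-2-one | OCc1ccc(OCc2ccc(OC)cc2)c(=O)o1 | intermediate
6 | 3-[(4-methoxybenzyl)oxy]-2-oxo-2H-pyran-6-carbaldehyde | O=Cc1ccc(OCc2ccc(OC)cc2)c(=O)o1 | intermediate
7 | {1-[2,4-bis(benzyloxy)-6-(trimethylsilyloxy)phenyl]ethenyloxy}trimethylsilane (bis-silyl enol ether of 2) | C=C(O[Si](C)(C)C)c1c(O[Si](C)(C)C)cc(OCc2ccccc2)cc1OCc1ccccc1 | intermediate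
8 | 6-{(1R)-3-[2,4-bis(benzyloxy)-6-hydroxyphenyl]-1-hydroxy-3-oxopropyl}-3-[(4-methoxybenzyl)oxy]-2H-pyran-2-one | O[C@H](CC(=O)c1c(O)cc(OCc2ccccc2)cc1OCc1ccccc1)c1ccc(OCc2ccc(OC)cc2)c(=O)o1 | intermediate
9 | (2S)-5,7-bis(benzyloxy)-2-{3-[(4-methoxybenzyl)oxy]-2-oxo-2H-pyran-6-yl}chroman-4-one | O=C1C[C@@H](c2ccc(OCc3ccc(OC)cc3)c(=O)o2)Oc2cc(OCc3ccccc3)cc(OCc3ccccc3)c21 | intermediate
10 | (2S)-5,7-bis(benzyloxy)-2-(3-hydroxy-2-oxo-2H-pyran-6-yl)chroman-4-one | O=C1C[C@@H](c2ccc(O)c(=O)o2)Oc2cc(OCc3ccccc3)cc(OCc3ccccc3)c21 | intermediate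
11 | 1-[2,4-bis(benzyloxy)-6-(methoxymethoxy)phenyl]ethan-1-one | CC(=O)c1c(OCOC)cc(OCc2ccccc2)cc1OCc1ccccc1 | intermediate
12 | 4-hydroxy-3-iodobenzaldehyde | O=Cc1ccc(O)c(I)c1 | starting material
13 | 3-iodo-4-(methoxymethoxy)benzaldehyde | O=Cc1ccc(OCOC)c(I)c1 | intermediate
14 | (E)-1-[2,4-bis(benzyloxy)-6-(methoxymethoxy)phenyl]-3-[3-iodo-4-(methoxymethoxy)phenyl]prop-2-en-1-one | O=C(/C=C/c1ccc(OCOC)c(I)c1)c1c(OCOC)cc(OCc2ccccc2)cc1OCc1ccccc1 | intermediate
15 | [2,4-bis(benzyloxy)-6-(methoxymethoxy)phenyl]{(2R,3S)-3-[3-iodo-4-(methoxymethoxy)phenyl]oxiran-2-yl}methanone | O=C([C@@H]1O[C@H]1c1ccc(OCOC)c(I)c1)c1c(OCOC)cc(OCc2ccccc2)cc1OCc1ccccc1 | intermediate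
16 | (2R,3R)-5,7-bis(benzyloxy)-3-hydroxy-2-(4-hydroxy-3-iodophenyl)chroman-4-one | Oc1ccc(cc1I)[C@H]1Oc2cc(OCc3ccccc3)cc(OCc3ccccc3)c2C(=O)[C@@H]1O | intermediate
17 | (2R,3R)-5,7-bis(benzyloxy)-3-(tert-butyldimethylsilyloxy)-2-[4-(tert-butyldimethylsilyloxy)-3-iodophenyl]chroman-4-one | CC(C)(C)[Si](C)(C)Oc1ccc(cc1I)[C@H]1Oc2cc(OCc3ccccc3)cc(OCc3ccccc3)c2C(=O)[C@@H]1O[Si](C)(C)C(C)(C)C | intermediate
18 | ethynyltrimethylsilane | C#C[Si](C)(C)C | starting material
19 | (2R,3R)-5,7-bis(benzyloxy)-3-(tert-butyldimethylsilyloxy)-2-{4-(tert-butyldimethylsilyloxy)-3-[(trimethylsilyl)ethynyl]phenyl}chroman-4-one | CC(C)(C)[Si](C)(C)Oc1ccc(cc1C#C[Si](C)(C)C)[C@H]1Oc2cc(OCc3ccccc3)cc(OCc3ccccc3)c2C(=O)[C@@H]1O[Si](C)(C)C(C)(C)C | intermediate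
20 | (2R,3R)-5,7-bis(benzyloxy)-3-(tert-butyldimethylsilyloxy)-2-(3-ethynyl-4-hydroxyphenyl)chroman-4-one | Oc1ccc(cc1C#C)[C@H]1Oc2cc(OCc3ccccc3)cc(OCc3ccccc3)c2C(=O)[C@@H]1O[Si](C)(C)C(C)(C)C | intermediate
21 | dichlorodiisopropylsilane | CC(C)[Si](Cl)(Cl)C(C)C | starting material
22 | (2R,3R)-5,7-bis(benzyloxy)-3-(tert-butyldimethylsilyloxy)-2-{4-[chloro(diisopropyl)silyloxy]-3-ethynylphenyl}chroman-4-one | CC(C)[Si](Cl)(C(C)C)Oc1ccc(cc1C#C)[C@H]1Oc2cc(OCc3ccccc3)cc(OCc3ccccc3)c2C(=O)[C@@H]1O[Si](C)(C)C(C)(C)C | intermediate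
23 | (2S)-5,7-bis(benzyloxy)-2-[3-({[4-((2R,3R)-5,7-bis(benzyloxy)-3-(tert-butyldimethylsilyloxy)-4-oxochroman-2-yl)-2-ethynylphenoxy]diisopropylsilyl}oxy)-2-oxo-2H-pyran-6-yl]chroman-4-one | O=C1C[C@@H](c2ccc(O[Si](C(C)C)(C(C)C)Oc3ccc(cc3C#C)[C@H]3Oc4cc(OCc5ccccc5)cc(OCc5ccccc5)c4C(=O)[C@@H]3O[Si](C)(C)C(C)(C)C)c(=O)o2)Oc2cc(OCc3ccccc3)cc(OCc3ccccc3)c21 | intermediate
24 | cycloadduct: 2-oxabicyclo[2.2.2]octa-5,7-dien-3-one with the (2S)-flavanone on bridgehead C1, the siloxy oxygen on bridgehead C4 and ring E on C8, the O–Si–O bridge closing a seven-membered ring (both bridgehead epimers) | O=C1C[C@@H](C23OC(=O)C4(C=C2)O[Si](C(C)C)(C(C)C)Oc2ccc(cc2C4=C3)[C@H]2Oc3cc(OCc4ccccc4)cc(OCc4ccccc4)c3C(=O)[C@@H]2O[Si](C)(C)C(C)(C)C)Oc2cc(OCc3ccccc3)cc(OCc3ccccc3)c21 | intermediate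
25 | 2-[(2S)-5,7-bis(benzyloxy)-4-oxochroman-2-yl]-10-[(2R,3R)-5,7-bis(benzyloxy)-3-(tert-butyldimethylsilyloxy)-4-oxochroman-2-yl]-6,6-diisopropyldibenzo[d,f][1,3,2]dioxasilepine | O=C1C[C@@H](c2ccc3O[Si](C(C)C)(C(C)C)Oc4ccc(cc4-c3c2)[C@H]2Oc3cc(OCc5ccccc5)cc(OCc5ccccc5)c3C(=O)[C@@H]2O[Si](C)(C)C(C)(C)C)Oc2cc(OCc3ccccc3)cc(OCc3ccccc3)c21 | intermediate
26 | (2R,3R)-5,7-bis(benzyloxy)-2-{3-[5-((2S)-5,7-bis(benzyloxy)-4-oxochroman-2-yl)-2-hydroxyphenyl]-4-hydroxyphenyl}-3-hydroxychroman-4-one | O=C1C[C@@H](c2ccc(O)c(-c3cc([C@H]4Oc5cc(OCc6ccccc6)cc(OCc6ccccc6)c5C(=O)[C@@H]4O)ccc3O)c2)Oc2cc(OCc3ccccc3)cc(OCc3ccccc3)c21 | intermediate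
27 | (2R,3R)-2-{3-[5-((2S)-5,7-dihydroxy-4-oxochroman-2-yl)-2-hydroxyphenyl]-4-hydroxyphenyl}-3,5,7-trihydroxychroman-4-one (CNP0201582.1) | O=C1C[C@@H](c2ccc(O)c(-c3cc([C@H]4Oc5cc(O)cc(O)c5C(=O)[C@@H]4O)ccc3O)c2)Oc2cc(O)cc(O)c21 | target

Total step count: 19. Longest linear sequence: 12 steps (steps 1, 8, 10, 11, 12, 13, 14, 15, 16, 17, 18, 19).

Steps most likely to fail

Step 17 (the only step beyond precedent). The cycloaddition may be too slow at temperatures the bis(aryloxy)silane tolerates, so that Si–O exchange and oligomerisation, or thermal ring opening at flavanone C2, overtake ring formation. The fallback gives up the pyrone as ring B precursor and makes the C3'–C3''' bond by known cross-coupling; it sets out from 17 (together with 7 and 13) and comes back to the route at 26. Iodide 17 would be converted by Miyaura borylation (bis(pinacolato)diboron, PdCl2(dppf), KOAc, dioxane) into the pinacol boronate of the protected dihydroflavonol F1. In parallel, enol ether 7 would be added to aldehyde 13 under the conditions of step 5 to give the (3R)-aldol 1-[2,4-bis(benzyloxy)-6-hydroxyphenyl]-3-hydroxy-3-[3-iodo-4-(methoxymethoxy)phenyl]propan-1-one F2. Mitsunobu closure as in step 6 would turn it into (2S)-5,7-bis(benzyloxy)-2-[3-iodo-4-(methoxymethoxy)phenyl]chroman-4-one F3. Suzuki–Miyaura coupling of the two halves (Pd(PPh3)4, CsF, DME, so as to avoid hydroxide at the flavanone) would give the fully protected biaryl F4. Methanolic HCl would then remove the MOM ether and both silyl ethers (HF·pyridine afterwards if the C3'' silyl ether persists) to give 26.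

Step 16. Double substitution at silicon may give symmetrical bis-ethers, and the mixed bis(aryloxy)silane may hydrolyse during isolation. The fallback builds the unsymmetrical silyl ketal through a monofunctional hydrosilane, which cannot react twice and can be purified; it sets out from 20 and comes back at 23. Phenol 20 would be silylated with chlorodiisopropylsilane (imidazole, CH2Cl2) to the aryloxy(diisopropyl)silane F5. N-Bromosuccinimide (CH2Cl2, 0 °C) would convert its Si–H bond into the bromosilane F6, and this, in the same flask, would be treated with 10 and Et3N to give 23.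

Step 5. Facial selectivity at the aldehyde may be poor or addition of the hindered enol ether slow, with dehydration of the aldol on work-up. The fallback drops asymmetric C–C bond formation in favour of a racemic synthesis with resolution; it sets out from 2 and 6 and comes back at 9. The dilithio derivative of 2 (LiHMDS, 2.2 equiv, THF, −78 °C) would add to 6 to give the racemic aldol F7, and Mitsunobu closure as in step 6 would give the racemic flavanone F8. Its enantiomers would be separated on a cellulose tris(3,5-dimethylphenylcarbamate) phase to supply (2S)-9, while the (2R)-enantiomer could be racemised with mild base through reversible ring opening and recycled.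

Further compounds
F1 | step 17 | (2R,3R)-5,7-bis(benzyloxy)-3-(tert-butyldimethylsilyloxy)-2-[4-(tert-butyldimethylsilyloxy)-3-(4,4,5,5-tetramethyl-1,3,2-dioxaborolan-2-yl)phenyl]chroman-4-one | CC(C)(C)[Si](C)(C)Oc1ccc(cc1B1OC(C)(C)C(C)(C)O1)[C@H]1Oc2cc(OCc3ccccc3)cc(OCc3ccccc3)c2C(=O)[C@@H]1O[Si](C)(C)C(C)(C)C
F2 | step 17 | (3R)-1-[2,4-bis(benzyloxy)-6-hydroxyphenyl]-3-hydroxy-3-[3-iodo-4-(methoxymethoxy)phenyl]propan-1-one | O[C@H](CC(=O)c1c(O)cc(OCc2ccccc2)cc1OCc1ccccc1)c1ccc(OCOC)c(I)c1
F3 | step 17 | (2S)-5,7-bis(benzyloxy)-2-[3-iodo-4-(methoxymethoxy)phenyl]chroman-4-one | O=C1C[C@@H](c2ccc(OCOC)c(I)c2)Oc2cc(OCc3ccccc3)cc(OCc3ccccc3)c21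
F4 | step 17 | (2R,3R)-5,7-bis(benzyloxy)-2-{3-[5-((2S)-5,7-bis(benzyloxy)-4-oxochroman-2-yl)-2-(methoxymethoxy)phenyl]-4-(tert-butyldimethylsilyloxy)phenyl}-3-(tert-butyldimethylsilyloxy)chroman-4-one | O=C1C[C@@H](c2ccc(OCOC)c(-c3cc([C@H]4Oc5cc(OCc6ccccc6)cc(OCc6ccccc6)c5C(=O)[C@@H]4O[Si](C)(C)C(C)(C)C)ccc3O[Si](C)(C)C(C)(C)C)c2)Oc2cc(OCc3ccccc3)cc(OCc3ccccc3)c21
F5 | step 16 | (2R,3R)-5,7-bis(benzyloxy)-3-(tert-butyldimethylsilyloxy)-2-{4-[(diisopropylsilyl)oxy]-3-ethynylphenyl}chroman-4-one | CC(C)[SiH](C(C)C)Oc1ccc(cc1C#C)[C@H]1Oc2cc(OCc3ccccc3)cc(OCc3ccccc3)c2C(=O)[C@@H]1O[Si](C)(C)C(C)(C)C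
F6 | step 16 | (2R,3R)-5,7-bis(benzyloxy)-3-(tert-butyldimethylsilyloxy)-2-{4-[bromo(diisopropyl)silyloxy]-3-ethynylphenyl}chroman-4-one | CC(C)[Si](Br)(C(C)C)Oc1ccc(cc1C#C)[C@H]1Oc2cc(OCc3ccccc3)cc(OCc3ccccc3)c2C(=O)[C@@H]1O[Si](C)(C)C(C)(C)C
F7 | step 5 | racemic 6-{3-[2,4-bis(benzyloxy)-6-hydroxyphenyl]-1-hydroxy-3-oxopropyl}-3-[(4-methoxybenzyl)oxy]-2H-pyran-2-one | OC(CC(=O)c1c(O)cc(OCc2ccccc2)cc1OCc1ccccc1)c1ccc(OCc2ccc(OC)cc2)c(=O)o1
F8 | step 5 | racemic 5,7-bis(benzyloxy)-2-{3-[(4-methoxybenzyl)oxy]-2-oxo-2H-pyran-6-yl}chroman-4-one | O=C1CC(c2ccc(OCc3ccc(OC)cc3)c(=O)o2)Oc2cc(OCc3ccccc3)cc(OCc3ccccc3)c21
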